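**Strategy.** The 2-pyranone ring (O1, C2–C6) is disconnected at the C3–C4 bond. Seen this way, O1–C2(=O)–C3(OMe) is a methoxyacetyl group carried by the enol oxygen on C6. C4 is the ester carbon of an α-methyl β-keto ester (C4–C5–C6). A single base-induced intramolecular Claisen acylation therefore closes the heterocycle with all substituents, side chain included, already in place. It also liberates the 4-OH for the final methylation. The precursor is the Z enol methoxyacetate of the side-chain-bearing β-keto ester. The E trisubstituted side-chain alkene comes from a zirconium-catalysed carboalumination.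

Key step: step 7

Remark on the chemistry: the sp3 carbon between the two carbonyl groups of the malonate half-ester and of the β-keto ester is racemic. It becomes sp2 in step 6. The target has no stereocentre, only the E alkene. In the cyclisation precursor, CO2Me on C2 and the acyloxy oxygen on C3 are the senior groups and lie cis, hence 2Z.

**Step 1**
Reactants: 1 (6-bromohexyl)benzene; 2 lithium acetylide–ethylenediamine complex
Product: 3 8-phenyl-1-octyne
Conditions: LiC≡CH·H2NCH2CH2NH2 (1.3 equiv), DMSO, 0 °C → rt
Reagents that add atoms: none
Why: SN2 alkylation of an acetylide by an unhindered primary bromide in a dipolar aprotic solvent is the standard entry to a terminal alkyne, and nothing else in 1 reacts.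

**Step 2**
Reactants: 3 8-phenyl-1-octyne; 4 oxirane
Product: 7 (E)-4-methyl-10-phenyldec-3-en-1-ol, via alkenylalane 5 (not isolated), via lithium alanate 6 (not isolated)
Conditions: AlMe3 (2 equiv), Cp2ZrCl2 (0.2 equiv), CH2Cl2, 0 °C → rt; volatiles removed in vacuo; n-BuLi (1 equiv), hexane–THF, 0 °C; oxirane (3 equiv), −30 °C → rt; 1 M HCl
Reagents that add atoms: trimethylaluminium, C[Al](C)C (the C4 methyl of 7; the AlMe2 group of 5 and 6); n-butyllithium, [Li]CCCC (butyl and lithium of 6 only)
Why: Negishi zirconium-catalysed carboalumination adds CH3 and Al syn across the terminal alkyne with Al at the terminus, which fixes the E geometry, and the alanate made with n-BuLi is nucleophilic enough to open oxirane (SN2) with retention at the alkenyl carbon.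

**Step 3**
Reactants: 7 (E)-4-methyl-10-phenyldec-3-en-1-ol
Product: 9 (E)-4-methyl-10-phenyldec-3-enoic acid, via aldehyde 8 (not isolated)
Conditions: TEMPO (0.2 equiv), PhI(OAc)2 (2.2 equiv), MeCN–H2O 1:1, rt
Reagents that add atoms: water, O (second oxygen of the carboxyl group)
Why: The oxoammonium-catalysed TEMPO/PhI(OAc)2 oxidation takes the primary alcohol through aldehyde 8 and its hydrate to the acid under weakly acidic, metal-free conditions that neither attack the trisubstituted alkene nor move it into conjugation.

**Step 4**
Reactants: 10 dimethyl methylmalonate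
Product: 11 potassium methyl methylmalonate
Conditions: KOH (1.0 equiv), MeOH, 0 °C → rt; concentrate, triturate with Et2O
Reagents that add atoms: potassium hydroxide, [K+].[OH-]
Why: Mono-saponification with one equivalent of KOH stops at the half-ester because the carboxylate formed deactivates the remaining ester towards hydroxide and the potassium salt separates from the medium.

**Step 5**
Reactants: 9 (E)-4-methyl-10-phenyldec-3-enoic acid; 11 potassium methyl methylmalonate
Product: 14 methyl (E)-2,6-dimethyl-3-oxo-12-phenyldodec-5-enoate, via acyl imidazolide 12 (not isolated), via magnesium malonate chelate 13 (not isolated)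
Conditions: 9, 1,1'-carbonyldiimidazole (1.1 equiv), THF, rt; separately 11 (2 equiv), MgCl2, Et3N, MeCN, rt; combine, rt → 40 °C; 1 M HCl
Reagents that add atoms: 1,1'-carbonyldiimidazole, O=C(n1ccnc1)n1ccnc1 (imidazolyl group of 12 only); magnesium chloride, [Mg+2].[Cl-].[Cl-] (magnesium of 13 only)
Why: The Masamune–Brooks homologation (decarboxylative Claisen condensation) C-acylates the magnesium-chelated malonate half-ester with the neutral imidazolide and loses CO2, so the β-keto ester forms without strong base and stays bound as its magnesium chelate, which keeps the β,γ-alkene where it is.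

**Step 6**
Reactants: 14 methyl (E)-2,6-dimethyl-3-oxo-12-phenyldodec-5-enoate; 15 methoxyacetyl chloride
Product: 17 methyl (2Z,5E)-3-(methoxyacetoxy)-2,6-dimethyl-12-phenyldodeca-2,5-dienoate, via sodium enolate 16 (not isolated)
Conditions: NaH (1.0 equiv), Et2O, 0 °C; MeOCH2COCl (1.05 equiv), −20 → 0 °C; cold aqueous wash, rapid filtration through deactivated silica
Reagents that add atoms: sodium hydride, [Na+].[H-] (sodium of 16 only)
Why: O-acylation of a β-keto ester enolate: in diethyl ether the sodium enolate is a U-shaped chelate with both oxygens on the same side, its fully substituted C2 resists C-acylation by the hard acid chloride, and capture at the ketone-derived oxygen should therefore give the Z enol ester, in line with the Z-selective enol phosphate and enol sulfonate preparations from such chelates.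

**Step 7**
Reactants: 17 methyl (2Z,5E)-3-(methoxyacetoxy)-2,6-dimethyl-12-phenyldodeca-2,5-dienoate
Product: 20 4-hydroxy-3-methoxy-5-methyl-6-[(E)-3-methyl-9-phenylnon-2-enyl]-2H-pyran-2-one, via lithium ester enolate 18 (not isolated), via lithium pyranonolate 19 (not isolated)
Conditions: 17 added slowly to LiN(SiMe3)2 (2.1 equiv), THF (dilute), −78 °C; → −20 °C; 1 M HCl at −20 °C
Reagents that add atoms: lithium bis(trimethylsilyl)amide, [Li+].C[Si](C)(C)[N-][Si](C)(C)C (lithium of 18 and 19 only; nothing remains in 20)
Why: Proposed new method: LiN(SiMe3)2 removes a proton from the CH2 of the methoxyacetyl group (acidified by the α-oxygen and the enol-ester linkage, and guided by lithium chelation between the methoxy and carbonyl oxygens) to give ester enolate 18, whose carbon (future C3) adds to the methyl ester carbon (future C4) held cis on the C5=C6 double bond; collapse of the adduct expels methoxide, and the β-keto lactone is deprotonated at once to the delocalised 4-oxido-2-pyranone 19, an irreversible sink. The closest known reactions are the Dieckmann-type closure of methyl O-acylsalicylates to 4-hydroxycoumarins, the Lacey–Dieckmann synthesis of tetronic acids and the closure of β-acyloxy esters to 5,6-dihydro-4-hydroxy-2-pyranones; the new element is that the O-acyl group sits on an acyclic enol. The one ring formed, the 2-pyranone, closes in a 6-(enolendo)-exo-trig mode, which is favoured for enolates, and no stereocentre is created. The step needs deprotonation of the acyl CH2 in preference to the doubly allylic C4–H2 (future C1'): in the Z isomer that CH2 lies trans to the ester carbonyl, so lithium-directed γ-deprotonation has no handle, whereas the acyl CH2 sits inside a chelate. Slow addition of 17 to 2.1 equiv of cold base turns each molecule into its enolate before methoxide appears, so neither methoxide nor 18 finds unreacted activated enol ester to cleave, and no amide base is left at the end to metalate C1' of 19. Staying at or below −20 °C restrains loss of methoxyketene from 18.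

**Step 8**
Reactants: 20 4-hydroxy-3-methoxy-5-methyl-6-[(E)-3-methyl-9-phenylnon-2-enyl]-2H-pyran-2-one
Product: 21 lehualide E, 3,4-dimethoxy-5-methyl-6-[(E)-3-methyl-9-phenylnon-2-enyl]-2H-pyran-2-one
Conditions: Me2SO4 (1.2 equiv), K2CO3 (1.5 equiv), acetone, rt → 40 °C; aq. NH3 quench; chromatography
Reagents that add atoms: dimethyl sulfate, COS(=O)(=O)OC
Why: Alkylation of the vinylogous carboxylate of a 4-hydroxy-2-pyranone with Me2SO4/K2CO3 in acetone is the standard O-methylation that favours the 4-methoxy-2-pyranone over the 2-methoxy-4-pyranone (removable by chromatography), and carbonate is too weak a base to move the skipped alkene.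

**Compound list**
1 | (6-bromohexyl)benzene | BrCCCCCCc1ccccc1 | starting material
2 | lithium acetylide–ethylenediamine complex | [Li+].[C-]#C.NCCN | starting material
3 | 8-phenyl-1-octyne | C#CCCCCCCc1ccccc1 | intermediate
4 | oxirane | C1CO1 | starting material
5 | dimethyl[(E)-2-methyl-8-phenyloct-1-en-1-yl]alane (Al and new CH3 cis) | C[Al](C)/C=C(\C)CCCCCCc1ccccc1 | intermediate
6 | lithium butyl(dimethyl)[(E)-2-methyl-8-phenyloct-1-en-1-yl]alanate | [Li+].CCCC[Al-](C)(C)/C=C(\C)CCCCCCc1ccccc1 | intermediate
7 | (E)-4-methyl-10-phenyldec-3-en-1-ol | OCC/C=C(\C)CCCCCCc1ccccc1 | intermediate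
8 | (E)-4-methyl-10-phenyldec-3-enal | O=CC/C=C(\C)CCCCCCc1ccccc1 | intermediate
9 | (E)-4-methyl-10-phenyldec-3-enoic acid | OC(=O)C/C=C(\C)CCCCCCc1ccccc1 | intermediate
10 | dimethyl methylmalonate | COC(=O)C(C)C(=O)OC | starting material
11 | potassium methyl methylmalonate (racemic) | [K+].[O-]C(=O)C(C)C(=O)OC | intermediate
12 | (E)-1-(imidazol-1-yl)-4-methyl-10-phenyldec-3-en-1-one | O=C(C/C=C(\C)CCCCCCc1ccccc1)n1ccnc1 | intermediate
13 | magnesium enolate-carboxylate chelate of methyl hydrogen methylmalonate | COC1=C(C)C(=O)O[Mg]O1 | intermediate
14 | methyl (E)-2,6-dimethyl-3-oxo-12-phenyldodec-5-enoate (racemic at C2) | COC(=O)C(C)C(=O)C/C=C(\C)CCCCCCc1ccccc1 | intermediate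
15 | methoxyacetyl chloride | COCC(Cl)=O | starting material
16 | sodium enolate of 14, chelated, ester and O− cis | [Na+].COC(=O)/C(C)=C([O-])/C/C=C(\C)CCCCCCc1ccccc1 | intermediate
17 | methyl (2Z,5E)-3-(methoxyacetoxy)-2,6-dimethyl-12-phenyldodeca-2,5-dienoate | COC(=O)/C(C)=C(OC(=O)COC)/C/C=C(\C)CCCCCCc1ccccc1 | intermediate
18 | lithium enolate of 17 at the methoxyacetyl group (OMe and OLi cis, chelated) | [Li+].CO/C=C(\[O-])O/C(C/C=C(\C)CCCCCCc1ccccc1)=C(/C)C(=O)OC | intermediate
19 | lithium 3-methoxy-5-methyl-6-[(E)-3-methyl-9-phenylnon-2-enyl]-2-oxo-2H-pyran-4-olate | [Li+].COc1c([O-])c(C)c(C/C=C(\C)CCCCCCc2ccccc2)oc1=O | intermediate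
20 | 4-hydroxy-3-methoxy-5-methyl-6-[(E)-3-methyl-9-phenylnon-2-enyl]-2H-pyran-2-one | COc1c(O)c(C)c(C/C=C(\C)CCCCCCc2ccccc2)oc1=O | intermediate
21 | lehualide E | COc1c(C)c(C/C=C(\C)CCCCCCc2ccccc2)oc(=O)c1OC | target

**Step count.** Total steps: 8. Longest linear sequence: 7 (steps 1, 2, 3, 5, 6, 7, 8); step 4 is a side branch.

**Steps most likely to fail**

1. **Step 7.**
   - Risk: ring closure may be outrun by metalation at the doubly allylic CH2 followed by migration of the side-chain alkene into conjugation. It may also be outrun by fragmentation of the ester enolate through loss of ketene, or by intermolecular acyl transfer.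
   - Fallback: this uses known chemistry and forms O1–C2 last by lactonising an open-chain 3,5-dioxo ester. It sets out from 7 and comes back at 20.
   - Alcohol 7 is oxidised with Dess–Martin periodinane (CH2Cl2, NaHCO3) to aldehyde 8, this time isolated.
   - The lithium enolate of methyl methoxyacetate is acylated with propanoyl chloride (crossed Claisen) to give methyl 2-methoxy-3-oxopentanoate F1.
   - NaH and then n-BuLi convert it into the sodium lithium dianion F2, which adds through its terminal carbon to 8 at −78 °C. This gives methyl (E)-5-hydroxy-2-methoxy-4,8-dimethyl-3-oxo-14-phenyltetradec-7-enoate F3 as a diastereomer mixture of no consequence.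
   - Dess–Martin oxidation gives methyl (E)-2-methoxy-4,8-dimethyl-3,5-dioxo-14-phenyltetradec-7-enoate F4.
   - DBU in toluene closes the lactone with loss of methanol to 20.

2. **Step 6.**
   - Risk: chelate control may erode so that the double-bond geometry is not uniform. Acylation at carbon may compete, and the activated enol ester may hydrolyse on isolation.
   - Fallback: stereocontrol at the acylation is given up and the ring closure is used to sort the isomers. It sets out from 14 and comes back at 20, with recovered material re-entering at 14.
   - The crude acylation mixture of 17 and methyl (2E,5E)-3-(methoxyacetoxy)-2,6-dimethyl-12-phenyldodeca-2,5-dienoate F5 is taken without chromatography into the conditions of step 7, where only the Z isomer can reach the ester carbon.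
   - After the quench, brief treatment with K2CO3/MeOH at 0 °C cleaves the remaining enol ester back to 14.
   - The acidic 20 is separated from neutral 14 by base extraction or chromatography, and 14 is acylated again.

3. **Step 8.**
   - Risk: the ambident pyranone anion may be methylated at the lactone carbonyl oxygen rather than at O4, a drift encouraged by the two substituents flanking O4.
   - Fallback: the alkylation of an anion is replaced by a base-free Mitsunobu etherification (MeOH, PPh3, diisopropyl azodicarboxylate, THF, 0 °C → rt). In this reaction 4-hydroxy-2-pyranones are known to act as acidic pronucleophiles and give 4-alkoxy-2-pyranones.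
   - It sets out from 20 and comes back at 21 directly, and it makes no compound outside the list (entry F0).

**Further compounds**
F1 | step 7 | methyl 2-methoxy-3-oxopentanoate | CCC(=O)C(OC)C(=O)OC
F2 | step 7 | sodium lithium dianion of methyl 2-methoxy-3-oxopentanoate (enolate geometry not defined) | [Na+].[Li+].CC=C([O-])C(OC)=C([O-])OC
F3 | step 7 | methyl (E)-5-hydroxy-2-methoxy-4,8-dimethyl-3-oxo-14-phenyltetradec-7-enoate | COC(=O)C(OC)C(=O)C(C)C(O)C/C=C(\C)CCCCCCc1ccccc1
F4 | step 7 | methyl (E)-2-methoxy-4,8-dimethyl-3,5-dioxo-14-phenyltetradec-7-enoate | COC(=O)C(OC)C(=O)C(C)C(=O)C/C=C(\C)CCCCCCc1ccccc1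
F5 | step 6 | methyl (2E,5E)-3-(methoxyacetoxy)-2,6-dimethyl-12-phenyldodeca-2,5-dienoate | COC(=O)/C(C)=C(/OC(=O)COC)C/C=C(\C)CCCCCCc1ccccc1
F0 | step 8 | none | none
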